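## The problem

- Target 26 is a biflavonoid: C3 of a naringenin-type flavanone is bonded to C8'' of an apigenin-type flavone. The 7''-oxygen, ortho to that bond, is a hydrogen sulfate and five other phenols are free.
- The C3–C8'' bond joins a stereogenic, enolisable sp3 carbon to an arene carbon flanked by two oxygens. It is hindered and poorly suited to a late coupling under strong base.
- The two stereocentres, C2 (R) and C3 (S), are trans. C3 is alpha to the C4 ketone and can be corrected by equilibration toward the trans isomer.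
- C2 is lost whenever the flavanone opens to a chalcone by beta-elimination of the ring A phenoxide. It must therefore be set absolutely and kept away from base once ring C exists: C2 can guide C3, but C3 cannot guide C2.
- The aryl sulfate does not survive acid or strong Lewis acid and must sit on one phenol out of six. This calls for late sulfation of a single unmasked hydroxyl and a neutral global deprotection.
- The enabling feature lies in ring C: the acyl carbon C4 and the ether oxygen O1 are bonded to the adjacent ring A carbons C4a and C8a. Removing those two carbons lets C4 and O1 close to the acyl–oxygen bond of a trans-3,4-diaryloxetan-2-one that already holds C2, C3 and both aryl groups.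
- The 5,7-dioxygenation of ring A is that of a 3,5-dialkoxybenzyne, whose alkoxy group beside the triple bond decides which aryne carbon receives oxygen. The flavone half is apigenin itself, and C8'' is ortho to O7'', which offers a sigmatropic entry to a C8'' substituent that also singles out the 7''-hydroxyl.

## Retrosynthesis

**From 26 back to 23.** The last bonds cut are the O–S bond of the sulfate and the benzylic C–O bonds of four benzyl ethers and one benzyl carbonate. Sulfation before global deprotection is what makes it selective, because in 24 the 7''-hydroxyl is the only free phenol. Hydrogenolysis of 25 then removes everything else in one neutral operation. This requires 23 to carry on the 7''-oxygen a group orthogonal to benzyl, here a methoxymethyl ether.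

**From 23 to 16 and 21.** The cut is O1–C8a and C4–C4a, the two bonds from ring C to ring A. The neighbouring cuts are C2–O1 (oxa-Michael closure of a chalcone) and C3–C8'' (arylation of a flavanone enolate). Unlike those, this cut leaves both stereocentres and the C3–C8'' bond complete in the precursor and needs no base at the flavanone stage. Precursor 16 is a four-membered lactone with no ring A; ring A arrives as aryne 22, released from 21. The forward reaction must deliver the lactone oxygen to one defined aryne carbon and then break the acyl–oxygen bond, not the benzylic C–O bond. The alkoxy group beside the triple bond of 22 and the electron-poor carbonate on the 4-aryl group of 16 serve these two demands.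

**From 16 to 10 and 11.** The lactone acyl–oxygen bond is cut first (hydroxy acid 15), then the bond between the two stereogenic carbons (aldol). A trans lactone corresponds to an anti aldol, because ring closure by carboxyl activation retains the carbinol configuration. An auxiliary-controlled aldol of imide 10 with aldehyde 11 is preferred to catalytic ketene–aldehyde cycloadditions, which usually give cis lactones and suit hindered arylketenes poorly. The acetate of 11 keeps the aldehyde electron-poor, is cleaved together with the auxiliary (13 to 14), and is replaced in the same flask by the benzyl carbonate that the lactone needs (15).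

**From 10 to 1.** The N–acyl bond is cut to acid 7 and auxiliary 8. The acetic acid side chain is traced back to an allyl group (7 from 6 from 5), and the allyl group is returned from C8 to O7 (4 from 3). The Claisen rearrangement of 3 forms the C8–C bond and in the same event frees the 7-hydroxyl as the one phenol that differs from the others; it is capped as the methoxymethyl ether 5. Ether 3 comes from apigenin 1 by alkylation of its most acidic hydroxyl (2) and benzylation of the other two. The whole flavone is thus bought, not built.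

**From 21 to 17.** The C–Si and O–S bonds are cut. The ortho-silyl triflate 21 comes from bromophenol 18 through silyl ether 19 and phenoxide 20, and 18 from commercial phenol 17 by ortho-bromination. The benzyl ethers of 17 end up as the 5- and 7-O-benzyl groups, removed in the last step.

## Roads not taken

**Alternative 1:** This road cuts the benzene ring of the flavone down to an alkyne. In the key step the 3-alkynylflavan A2 (a triisopropylsilyl ynol ether, C4 held as a silyl-protected alcohol) would be heated with 3-ethoxycyclobutenone A3 in a Danheiser benzannulation, giving phenol A1.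
- Merits: the three ring oxygens of A1 emerge differentiated (free phenol, silyl ether, ethyl ether), so the later sulfate site is marked by construction. The congested C3–C8'' bond is never made by coupling, because C3 only ever carries a slim alkyne.
- Weak points: A1 still lacks the pyranone, so ortho-acylation, chain extension and cyclodehydration must follow. C4 must be raised from alcohol to ketone. The ethyl ether has to be cleaved without harming the other groups. A2, with three contiguous stereocentres and an ynol ether, is itself a demanding target.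
- Comparison: in oxygen differentiation A1 is better than the chosen plan, which relies on a selective mono-allylation of 1. Against this the chosen plan takes the complete flavone from 1 and closes ring C as the last skeletal event, so only deprotection and sulfation follow.

**Alternative 2:** This road cuts C4a–C5 and C8–C8a, building ring A of the flavanone onto a finished heterocycle. Diene A6 would add to the 5-sulfinyl-2,3-dihydropyran-4-one A5 in a Diels–Alder reaction, and two eliminations would aromatise the adduct to the 5,7-dihydroxyflavanone A4.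
- Merits: cycloaddition–aromatisation of such dienes with sulfinyl enones is an established reaction type, more secure than the aryne insertion chosen here. Both stereocentres exist before the arene is formed, and the 5,7-diol is obtained free.
- Weak points: A5 must be made as a single enantiomer with an epimerisable C3 next to a vinylogous ester and a sulfoxide. The free 5- and 7-hydroxyls of A4 must then be protected under base, which is the condition that endangers C2, before the 7''-oxygen can be unmasked and sulfated alone.
- Comparison: alternative 2 is the better-precedented ring construction. The chosen plan offsets this with a short, auxiliary-controlled access to its precursor 16 and with benzyl ethers that are already in place on ring A when it arrives.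

**Alternative 3:** This road cuts C3–C4 and O1–C2. Acetal A9 would be ionised by a chiral phosphoric acid to a salicyl oxocarbenium ion (ortho-quinone methide type) that adds to the (E)-stilbene A8 in an oxa-[4+2] cycloaddition, giving the 4-methoxyflavan A7.
- Merits: it is the most convergent of the four plans. Both stereocentres would be set in one catalytic step, and the trans relationship follows from the alkene geometry.
- Weak points: A8 is a hindered, electron-poor stilbene and a weak nucleophile. Enantiocontrol over a 4-methoxy-substituted cation of this kind is uncertain. C4 emerges at the wrong oxidation level, so hydrolysis and oxidation to the ketone must follow on a substrate whose C3 is then epimerisable.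
- Comparison: in step count and catalytic stereocontrol alternative 3 is as good as or better than the chosen plan. The chosen plan offers a dependable auxiliary for the absolute configuration, ring C delivered directly as the ketone, and an unambiguous ring A regiochemistry.

Key step: step 13

## Route

Remarks on the chemistry:
- Fl stands for the 5-(benzyloxy)-2-[4-(benzyloxy)phenyl]-7-(methoxymethoxy)-4-oxo-4H-chromen-8-yl group.
- Assumption: the sulfate monoesters 25 and 26 are drawn as free hydrogen sulfates, as in the target structure. They would be handled as sodium salts, and 26 released as the acid by a final cation exchange.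
- Assumption: the facial sense of the magnesium aldol in step 8 is taken from the chelated-enolate model, not from a remembered example.
- Phenol 17, auxiliary 8 and aldehyde 11 are taken as commercial.

Step 1
Reactants: 1 apigenin
Product: 2 7-O-allylapigenin [5-hydroxy-2-(4-hydroxyphenyl)-7-(prop-2-enyloxy)-4H-chromen-4-one]
Conditions: allyl bromide (1.05 equiv), K2CO3 (1.0 equiv), DMF, 23 °C
Reagents that add atoms: allyl bromide, C=CCBr
Why: Williamson etherification; the 7-hydroxyl, para to the pyranone carbonyl, is the most acidic phenol, so one equivalent of weak base should alkylate it first, the 4'-hydroxyl reacts more slowly and the chelated 5-hydroxyl hardly at all.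

Step 2
Reactants: 2 7-O-allylapigenin
Product: 3 7-O-allyl-5,4'-di-O-benzylapigenin [5-(benzyloxy)-2-[4-(benzyloxy)phenyl]-7-(prop-2-enyloxy)-4H-chromen-4-one]
Conditions: benzyl bromide (3 equiv), K2CO3 (4 equiv), DMF, 70 °C
Reagents that add atoms: benzyl bromide, BrCc1ccccc1
Why: Williamson etherification; excess reagent and heat are used because the 5-hydroxyl is hydrogen-bonded to the carbonyl, and the allyl ether is inert to these conditions.

Step 3
Reactants: 3 7-O-allyl-5,4'-di-O-benzylapigenin
Product: 4 8-allyl-5,4'-di-O-benzylapigenin [5-(benzyloxy)-2-[4-(benzyloxy)phenyl]-7-hydroxy-8-(prop-2-enyl)-4H-chromen-4-one]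
Conditions: N,N-diethylaniline, 200 °C
Reagents that add atoms: none
Why: Aromatic Claisen rearrangement followed by tautomerisation; migration to C8 should be preferred over C6 because the C7–C8 bond of a chromone has the higher double-bond character and C6 is flanked by the 5-benzyloxy group.

Step 4
Reactants: 4 8-allyl-5,4'-di-O-benzylapigenin
Product: 5 8-allyl-5,4'-di-O-benzyl-7-O-(methoxymethyl)apigenin [Fl–CH2CH=CH2]
Conditions: MOMCl, i-Pr2NEt, CH2Cl2, 0 to 23 °C
Reagents that add atoms: chloromethyl methyl ether, COCCl
Why: Acetal protection of the only free phenol; the methoxymethyl ether withstands the oxidations, the enolate chemistry and fluoride, and is later removed without touching benzyl ethers.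

Step 5
Reactants: 5 8-allyl-5,4'-di-O-benzyl-7-O-(methoxymethyl)apigenin
Product: 6 2-Fl-acetaldehyde
Conditions: OsO4 (2 mol %), NaIO4 (4 equiv), 2,6-lutidine, 1,4-dioxane/H2O (3:1), 23 °C
Reagents that add atoms: OsO4, O=[Os](=O)(=O)=O (catalytic carrier of the new oxygen); sodium periodate, [Na+].[O-]I(=O)(=O)=O (terminal oxidant)
Why: Lemieux–Johnson oxidative cleavage of the terminal alkene; the flavone C2=C3 bond is part of a vinylogous ester and should not be dihydroxylated, and lutidine suppresses over-oxidation.

Step 6
Reactants: 6 2-Fl-acetaldehyde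
Product: 7 2-Fl-acetic acid
Conditions: NaClO2, NaH2PO4, 2-methyl-2-butene, t-BuOH/THF/H2O, 0 to 23 °C
Reagents that add atoms: sodium chlorite, [Na+].[O-]Cl=O
Why: Pinnick oxidation of the enolisable arylacetaldehyde under buffered conditions; the alkene scavenger traps hypochlorous acid before it can chlorinate the electron-rich rings.

Step 7
Reactants: 7 2-Fl-acetic acid; 8 (R)-4-benzyl-1,3-oxazolidin-2-one
Product: 10 (R)-4-benzyl-3-(2-Fl-acetyl)-1,3-oxazolidin-2-one, via mixed pivalic anhydride 9 (not isolated)
Conditions: PivCl, Et3N, THF, −20 °C; then 8, LiCl, −20 to 23 °C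
Reagents that add atoms: none
Why: N-Acylation of the oxazolidinone through the mixed pivalic anhydride, a standard one-flask procedure for arylacetic acids; the hindered pivaloyl carbonyl is not attacked.

Step 8
Reactants: 10 (R)-4-benzyl-3-(2-Fl-acetyl)-1,3-oxazolidin-2-one; 11 4-formylphenyl acetate
Product: 13 (R)-4-benzyl-3-[(2S,3R)-3-(4-acetoxyphenyl)-2-Fl-3-hydroxypropanoyl]-1,3-oxazolidin-2-one, via trimethylsilyl ether 12 (not isolated)
Conditions: MgCl2 (0.5 equiv), Et3N, TMSCl, EtOAc, 23 °C; then citric acid, MeOH, 23 °C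
Reagents that add atoms: none
Why: Evans magnesium-halide-catalysed anti-aldol reaction of a non-enolisable aromatic aldehyde; soft enolisation gives the chelated Z-enolate, the aldehyde should add to the face opposite the auxiliary benzyl group (setting the alpha carbon as S) through a boat-like transition state that gives the anti relationship (carbinol carbon R). In situ silylation of the aldolate blocks retro-aldol equilibration.

Step 9
Reactants: 13 (R)-4-benzyl-3-[(2S,3R)-3-(4-acetoxyphenyl)-2-Fl-3-hydroxypropanoyl]-1,3-oxazolidin-2-one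
Product: 15 (2S,3R)-3-[4-(benzyloxycarbonyloxy)phenyl]-2-Fl-3-hydroxypropanoic acid, via phenol acid 14 (not isolated)
Conditions: LiOH, H2O2, THF/H2O, 0 °C; Na2SO3; then CbzCl, NaHCO3, 0 °C; acidify to pH 3
Reagents that add atoms: lithium hydroperoxide formed from hydrogen peroxide, OO, and LiOH, [Li+].[OH-] (carboxyl oxygen); benzyl chloroformate, O=C(Cl)OCc1ccccc1
Why: Hydroperoxide cleaves the exocyclic imide carbonyl and the aryl acetate without touching either stereocentre; in the same flask, Schotten–Baumann acylation of the phenoxide (the only nucleophile reactive at this pH) installs the benzyl carbonate. The sensitive 4-hydroxybenzylic alcohol 14 is therefore never exposed to acid.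

Step 10
Reactants: 15 (2S,3R)-3-[4-(benzyloxycarbonyloxy)phenyl]-2-Fl-3-hydroxypropanoic acid
Product: 16 (3S,4R)-4-[4-(benzyloxycarbonyloxy)phenyl]-3-Fl-oxetan-2-one (trans)
Conditions: PhSO2Cl, pyridine, 0 °C
Reagents that add atoms: none
Why: Beta-lactonisation by carboxyl activation; the hydroxyl attacks the activated acyl carbon, so the carbinol configuration is retained and the anti acid gives the trans lactone. The carbonate on the 4-aryl ring lowers the tendency of the lactone to ionise at the benzylic carbon and lose carbon dioxide.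

Step 11
Reactants: 17 3,5-bis(benzyloxy)phenol
Product: 18 3,5-bis(benzyloxy)-2-bromophenol
Conditions: NBS, CH2Cl2, −78 °C
Reagents that add atoms: N-bromosuccinimide, O=C1CCC(=O)N1Br
Why: Electrophilic aromatic bromination; at low temperature in a non-polar solvent, delivery of bromine through hydrogen bonding to the phenol should favour the ortho position, and any para isomer is removed by chromatography.

Step 12
Reactants: 18 3,5-bis(benzyloxy)-2-bromophenol
Product: 21 3,5-bis(benzyloxy)-2-(trimethylsilyl)phenyl trifluoromethanesulfonate, via aryl silyl ether 19 (not isolated), via lithium silylphenoxide 20 (not isolated)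
Conditions: HMDS, THF, 65 °C; evaporate; n-BuLi, THF, −100 to −78 °C; Tf2O, −78 to 0 °C
Reagents that add atoms: hexamethyldisilazane, C[Si](C)(C)N[Si](C)(C)C; trifluoromethanesulfonic anhydride, O=S(=O)(OS(=O)(=O)C(F)(F)F)C(F)(F)F
Why: O-Silylation, bromine–lithium exchange, retro-Brook migration of silicon from oxygen to the ortho carbon, and O-triflation of the resulting phenoxide; this is the standard route to ortho-silylaryl triflates. Halogen–metal exchange at −100 °C is much faster than deprotonation of the benzyl ethers.

Step 13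
Reactants: 16 (3S,4R)-4-[4-(benzyloxycarbonyloxy)phenyl]-3-Fl-oxetan-2-one; 21 3,5-bis(benzyloxy)-2-(trimethylsilyl)phenyl trifluoromethanesulfonate
Product: 23 (2R,3S)-5,7-bis(benzyloxy)-2-[4-(benzyloxycarbonyloxy)phenyl]-3-Fl-chroman-4-one, via 3,5-bis(benzyloxy)benzyne 22 (not isolated)
Conditions: 21 (2 equiv, slow addition), CsF (4 equiv), MeCN/toluene (1:1), 23 °C
Reagents that add atoms: none
Why: Proposed new method: fluoride releases aryne 22 from 21, and the ring oxygen of the strained lactone 16, whose lone pair is poorly conjugated to the carbonyl, adds to the aryne carbon remote from the adjacent benzyloxy group; the aryl anion so formed lies ortho to the new O1–C8a bond, adds to the neighbouring acyl carbon through a four-membered transition state, and the tetrahedral intermediate collapses with cleavage of the acyl–oxygen bond, so that the two aryne carbons are inserted into that bond. A second channel leads to the same product: reversible opening of the lactone by fluoride at the acyl carbon would give a beta-alkoxide acyl fluoride, whose alkoxide adds to 22 and whose acyl fluoride captures the aryl anion in a 6-exo-trig acylation. The closest known reaction types are the sigma-insertion of arynes into the N–C(=O) bond of amides and ureas, the addition of carboxylic acids to arynes with acyl migration to ortho-hydroxyaryl ketones, and the annulation of salicylates with arynes to xanthones; none has been shown on the acyl–oxygen bond of a lactone. Ring C is closed by two-atom ring expansion of the four-membered ring (O1–C8a first, then C4–C4a), driven by the release of beta-lactone strain. No stereocentre is created: C2 and C3 are carried over from C4 and C3 of 16 because neither the benzylic C–O bond nor any bond at C3 is broken, and the trans product is also the thermodynamic epimer at C3. The step needs regioselectivity at the aryne (oxygen to C8a, acyl to C4a), which the benzyloxy group beside the triple bond secures by distortion and inductive stabilisation of the ortho anion. It also needs acyl–oxygen over alkyl–oxygen cleavage, which the electron-poor carbonate on the C2 aryl ring secures by disfavouring benzylic ionisation.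

Step 14
Reactants: 23 (2R,3S)-5,7-bis(benzyloxy)-2-[4-(benzyloxycarbonyloxy)phenyl]-3-Fl-chroman-4-one
Product: 24 (2R,3S)-5,7-bis(benzyloxy)-3-{5-(benzyloxy)-2-[4-(benzyloxy)phenyl]-7-hydroxy-4-oxo-4H-chromen-8-yl}-2-[4-(benzyloxycarbonyloxy)phenyl]chroman-4-one
Conditions: ZnBr2, n-PrSH, CH2Cl2, 0 °C
Reagents that add atoms: none
Why: Lewis-acid-assisted transfer of the methoxymethyl group to a thiol, a fast and mild acetal cleavage that leaves benzyl ethers and the aryl carbonate alone; no base is present, so C2 is not put at risk.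

Step 15
Reactants: 24 (2R,3S)-5,7-bis(benzyloxy)-3-{5-(benzyloxy)-2-[4-(benzyloxy)phenyl]-7-hydroxy-4-oxo-4H-chromen-8-yl}-2-[4-(benzyloxycarbonyloxy)phenyl]chroman-4-one
Product: 25 7''-O-hydrogen sulfate of 24 [(2R,3S)-configured; all benzyl ethers and the benzyl carbonate retained]
Conditions: SO3·pyridine (5 equiv), pyridine, 40 °C; aqueous NaHCO3 work-up (sodium salt)
Reagents that add atoms: sulfur trioxide–pyridine complex, [O-]S(=O)(=O)[n+]1ccccc1
Why: O-Sulfation of a phenol with an amine–sulfur trioxide complex, the standard method for flavonoid sulfates; the 7''-hydroxyl is the only free hydroxyl, so no selectivity is required, and pyridine is too weak a base to open the flavanone.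

Step 16
Reactants: 25 7''-O-hydrogen sulfate of 24
Product: 26 target, (2R,3S)-5,7-dihydroxy-3-[5-hydroxy-2-(4-hydroxyphenyl)-4-oxo-7-(sulfooxy)-4H-chromen-8-yl]-2-(4-hydroxyphenyl)chroman-4-one
Conditions: H2 (1 atm), Pd/C, THF/MeOH, 23 °C; then cation-exchange resin (H+ form), 0 °C
Reagents that add atoms: none
Why: Hydrogenolysis of four benzyl ethers and the benzyl carbonate (which then loses carbon dioxide) under neutral conditions; aryl sulfate salts are inert to hydrogen over palladium, and O-benzyl groups should be cleaved faster than the flavone double bond or the benzylic C2–O1 bond.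

## Compound list

1 | apigenin | O=c1cc(-c2ccc(O)cc2)oc2cc(O)cc(O)c12 | starting material
2 | 7-O-allylapigenin | C=CCOc1cc(O)c2c(=O)cc(-c3ccc(O)cc3)oc2c1 | intermediate
3 | 7-O-allyl-5,4'-di-O-benzylapigenin | C=CCOc1cc(OCc2ccccc2)c2c(=O)cc(-c3ccc(OCc4ccccc4)cc3)oc2c1 | intermediate
4 | 8-allyl-5,4'-di-O-benzylapigenin | C=CCc1c(O)cc(OCc2ccccc2)c2c(=O)cc(-c3ccc(OCc4ccccc4)cc3)oc12 | intermediate
5 | 8-allyl-5,4'-di-O-benzyl-7-O-(methoxymethyl)apigenin | C=CCc1c(OCOC)cc(OCc2ccccc2)c2c(=O)cc(-c3ccc(OCc4ccccc4)cc3)oc12 | intermediate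
6 | 2-Fl-acetaldehyde | O=CCc1c(OCOC)cc(OCc2ccccc2)c2c(=O)cc(-c3ccc(OCc4ccccc4)cc3)oc12 | intermediate
7 | 2-Fl-acetic acid | OC(=O)Cc1c(OCOC)cc(OCc2ccccc2)c2c(=O)cc(-c3ccc(OCc4ccccc4)cc3)oc12 | intermediate
8 | (R)-4-benzyl-1,3-oxazolidin-2-one | O=C1N[C@H](Cc2ccccc2)CO1 | starting material
9 | 2-Fl-acetic pivalic anhydride (formed in situ) | CC(C)(C)C(=O)OC(=O)Cc1c(OCOC)cc(OCc2ccccc2)c2c(=O)cc(-c3ccc(OCc4ccccc4)cc3)oc12 | intermediate
10 | (R)-4-benzyl-3-(2-Fl-acetyl)-1,3-oxazolidin-2-one | O=C(Cc1c(OCOC)cc(OCc2ccccc2)c2c(=O)cc(-c3ccc(OCc4ccccc4)cc3)oc12)N1[C@H](Cc2ccccc2)COC1=O | intermediate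
11 | 4-formylphenyl acetate | CC(=O)Oc1ccc(C=O)cc1 | starting material
12 | (R)-4-benzyl-3-[(2S,3R)-3-(4-acetoxyphenyl)-2-Fl-3-(trimethylsilyloxy)propanoyl]-1,3-oxazolidin-2-one (formed in situ) | O=C([C@@H](c1c(OCOC)cc(OCc2ccccc2)c2c(=O)cc(-c3ccc(OCc4ccccc4)cc3)oc12)[C@@H](O[Si](C)(C)C)c1ccc(OC(C)=O)cc1)N1[C@H](Cc2ccccc2)COC1=O | intermediate
13 | (R)-4-benzyl-3-[(2S,3R)-3-(4-acetoxyphenyl)-2-Fl-3-hydroxypropanoyl]-1,3-oxazolidin-2-one | O=C([C@@H](c1c(OCOC)cc(OCc2ccccc2)c2c(=O)cc(-c3ccc(OCc4ccccc4)cc3)oc12)[C@@H](O)c1ccc(OC(C)=O)cc1)N1[C@H](Cc2ccccc2)COC1=O | intermediate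
14 | (2S,3R)-2-Fl-3-hydroxy-3-(4-hydroxyphenyl)propanoic acid (formed in situ) | OC(=O)[C@@H](c1c(OCOC)cc(OCc2ccccc2)c2c(=O)cc(-c3ccc(OCc4ccccc4)cc3)oc12)[C@@H](O)c1ccc(O)cc1 | intermediate
15 | (2S,3R)-3-[4-(benzyloxycarbonyloxy)phenyl]-2-Fl-3-hydroxypropanoic acid | OC(=O)[C@@H](c1c(OCOC)cc(OCc2ccccc2)c2c(=O)cc(-c3ccc(OCc4ccccc4)cc3)oc12)[C@@H](O)c1ccc(OC(=O)OCc2ccccc2)cc1 | intermediate
16 | (3S,4R)-4-[4-(benzyloxycarbonyloxy)phenyl]-3-Fl-oxetan-2-one (trans) | O=C1O[C@@H](c2ccc(OC(=O)OCc3ccccc3)cc2)[C@@H]1c1c(OCOC)cc(OCc3ccccc3)c2c(=O)cc(-c3ccc(OCc4ccccc4)cc3)oc12 | intermediate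
17 | 3,5-bis(benzyloxy)phenol | Oc1cc(OCc2ccccc2)cc(OCc2ccccc2)c1 | starting material
18 | 3,5-bis(benzyloxy)-2-bromophenol | Oc1cc(OCc2ccccc2)cc(OCc2ccccc2)c1Br | intermediate
19 | [3,5-bis(benzyloxy)-2-bromophenoxy]trimethylsilane (formed in situ) | C[Si](C)(C)Oc1cc(OCc2ccccc2)cc(OCc2ccccc2)c1Br | intermediate
20 | lithium 3,5-bis(benzyloxy)-2-(trimethylsilyl)phenoxide (formed in situ) | [Li+].[O-]c1cc(OCc2ccccc2)cc(OCc2ccccc2)c1[Si](C)(C)C | intermediate
21 | 3,5-bis(benzyloxy)-2-(trimethylsilyl)phenyl trifluoromethanesulfonate | C[Si](C)(C)c1c(OCc2ccccc2)cc(OCc2ccccc2)cc1OS(=O)(=O)C(F)(F)F | intermediate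
22 | 3,5-bis(benzyloxy)benzyne (formed in situ) | C1#CC(OCc2ccccc2)=CC(OCc2ccccc2)=C1 | intermediate
23 | (2R,3S)-5,7-bis(benzyloxy)-2-[4-(benzyloxycarbonyloxy)phenyl]-3-Fl-chroman-4-one | O=C1c2c(OCc3ccccc3)cc(OCc3ccccc3)cc2O[C@@H](c2ccc(OC(=O)OCc3ccccc3)cc2)[C@@H]1c1c(OCOC)cc(OCc3ccccc3)c2c(=O)cc(-c3ccc(OCc4ccccc4)cc3)oc12 | intermediate
24 | (2R,3S)-5,7-bis(benzyloxy)-3-{5-(benzyloxy)-2-[4-(benzyloxy)phenyl]-7-hydroxy-4-oxo-4H-chromen-8-yl}-2-[4-(benzyloxycarbonyloxy)phenyl]chroman-4-one | O=C1c2c(OCc3ccccc3)cc(OCc3ccccc3)cc2O[C@@H](c2ccc(OC(=O)OCc3ccccc3)cc2)[C@@H]1c1c(O)cc(OCc3ccccc3)c2c(=O)cc(-c3ccc(OCc4ccccc4)cc3)oc12 | intermediate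
25 | 7''-O-hydrogen sulfate of 24 | O=C1c2c(OCc3ccccc3)cc(OCc3ccccc3)cc2O[C@@H](c2ccc(OC(=O)OCc3ccccc3)cc2)[C@@H]1c1c(OS(=O)(=O)O)cc(OCc3ccccc3)c2c(=O)cc(-c3ccc(OCc4ccccc4)cc3)oc12 | intermediate
26 | (2R,3S)-5,7-dihydroxy-3-[5-hydroxy-2-(4-hydroxyphenyl)-4-oxo-7-(sulfooxy)-4H-chromen-8-yl]-2-(4-hydroxyphenyl)chroman-4-one | O=C1c2c(O)cc(O)cc2O[C@@H](c2ccc(O)cc2)[C@@H]1c1c(OS(=O)(=O)O)cc(O)c2c(=O)cc(-c3ccc(O)cc3)oc12 | target

## Step count and least certain steps

Total: 16 steps. Longest linear sequence: 14 steps (1 to 26 through steps 1–10 and 13–16); the aryne precursor 21 takes two further steps (11 and 12).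

**Step 13 (key step, bears the label "Proposed new method:").**
- What may go wrong:
  - Addition of a more Lewis-basic site (the flavone carbonyl oxygen) to the aryne in place of the lactone oxygen.
  - Fluoride attack on the aryl carbonate, freeing a phenoxide that is then arylated.
  - Alkyl–oxygen instead of acyl–oxygen cleavage after O-arylation, i.e. insertion into the wrong C–O bond or decarboxylative fragmentation of the lactone.
  - Fluoride-induced enolisation and beta-elimination of the product, which would erode C2.
- Fallback (known chemistry, sets out from 15, returns at 23): the carboxylate of 15 is alkylated with allyl bromide and KHCO3 in DMF to give the allyl ester F1. The secondary alcohol of F1 is O-arylated by aryne 22 generated from 21 (CsF, MeCN, 23 °C), an O–H insertion that leaves the C–O bond at the stereocentre untouched, to give the 3,5-bis(benzyloxy)phenyl ether F2. Deallylation with Pd(PPh3)4 and morpholine gives the 3-aryloxypropanoic acid F3. Intramolecular Friedel–Crafts acylation (trifluoroacetic anhydride, CH2Cl2, 0 °C) ortho to the ether oxygen closes ring C to 23; the two ortho positions are equivalent, so only the 5,7-pattern can result.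

**Step 8.**
- What may go wrong: poor anti/syn or facial selectivity because the enolate carries a 2,6-disubstituted aryl group; sequestration of magnesium by the flavone carbonyl; retro-aldol equilibration before silylation. If only the sense of induction is opposite, the (S)-auxiliary is used.
- Fallback (sets out from 10, returns at 16): the dibutylboron enolate of 10 (Bu2BOTf, i-Pr2NEt, CH2Cl2, −78 °C) undergoes the syn-aldol reaction with 11 through a Zimmerman–Traxler chair to give the (2R,3R) adduct F4, whose carbinol configuration is already correct. Treatment as in step 9 gives the phenol acid F5 and then the carbonate acid F6. PhSO2Cl in pyridine closes the cis-lactone F7. Catalytic DBU epimerises the acidic C3 of F7 to the more stable trans-lactone 16. C3 is thus set by thermodynamics, not by the aldol.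

**Step 3.**
- What may go wrong: rearrangement to C6 as well as C8, giving regioisomers that are hard to separate.
- Fallback (sets out from 1, returns at 5): selective alkylation of 1 with chloromethyl methyl ether (i-Pr2NEt, acetone) gives 7-O-(methoxymethyl)apigenin F8. Benzylation as in step 2 gives the dibenzyl ether F9. Iodination with N-iodosuccinimide, directed to C8 by the para 5-alkoxy group, gives the 8-iodoflavone F10. Stille coupling with allyltributylstannane and Pd(PPh3)4 gives 5.

**Step 16.**
- What may go wrong: hydrogenolytic opening of the benzylic C2–O1 bond; partial saturation of the flavone C2''=C3'' bond; hydrolysis of the sulfate if the medium turns acidic.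
- Fallback (sets out from 24, returns at 26): 24 is sulfated with 2,2,2-trichloroethyl chlorosulfate (Et3N, DMAP, THF, 0 °C) to the neutral sulfate diester F11. The benzyl ethers and the benzyl carbonate are removed with BCl3 and pentamethylbenzene at −78 °C to give the pentaphenol F12, which should keep the trichloroethyl sulfate. Zn dust with HCO2NH4 in MeOH then releases the sulfate monoester 26.

## Further compounds

F1 | step 13 | prop-2-enyl (2S,3R)-3-[4-(benzyloxycarbonyloxy)phenyl]-2-Fl-3-hydroxypropanoate | C=CCOC(=O)[C@@H](c1c(OCOC)cc(OCc2ccccc2)c2c(=O)cc(-c3ccc(OCc4ccccc4)cc3)oc12)[C@@H](O)c1ccc(OC(=O)OCc2ccccc2)cc1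
F2 | step 13 | prop-2-enyl (2S,3R)-3-[3,5-bis(benzyloxy)phenoxy]-3-[4-(benzyloxycarbonyloxy)phenyl]-2-Fl-propanoate | C=CCOC(=O)[C@@H](c1c(OCOC)cc(OCc2ccccc2)c2c(=O)cc(-c3ccc(OCc4ccccc4)cc3)oc12)[C@@H](Oc1cc(OCc2ccccc2)cc(OCc2ccccc2)c1)c1ccc(OC(=O)OCc2ccccc2)cc1
F3 | step 13 | (2S,3R)-3-[3,5-bis(benzyloxy)phenoxy]-3-[4-(benzyloxycarbonyloxy)phenyl]-2-Fl-propanoic acid | OC(=O)[C@@H](c1c(OCOC)cc(OCc2ccccc2)c2c(=O)cc(-c3ccc(OCc4ccccc4)cc3)oc12)[C@@H](Oc1cc(OCc2ccccc2)cc(OCc2ccccc2)c1)c1ccc(OC(=O)OCc2ccccc2)cc1
F4 | step 8 | (R)-4-benzyl-3-[(2R,3R)-3-(4-acetoxyphenyl)-2-Fl-3-hydroxypropanoyl]-1,3-oxazolidin-2-one | O=C([C@H](c1c(OCOC)cc(OCc2ccccc2)c2c(=O)cc(-c3ccc(OCc4ccccc4)cc3)oc12)[C@@H](O)c1ccc(OC(C)=O)cc1)N1[C@H](Cc2ccccc2)COC1=O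
F5 | step 8 | (2R,3R)-2-Fl-3-hydroxy-3-(4-hydroxyphenyl)propanoic acid | OC(=O)[C@H](c1c(OCOC)cc(OCc2ccccc2)c2c(=O)cc(-c3ccc(OCc4ccccc4)cc3)oc12)[C@@H](O)c1ccc(O)cc1
F6 | step 8 | (2R,3R)-3-[4-(benzyloxycarbonyloxy)phenyl]-2-Fl-3-hydroxypropanoic acid | OC(=O)[C@H](c1c(OCOC)cc(OCc2ccccc2)c2c(=O)cc(-c3ccc(OCc4ccccc4)cc3)oc12)[C@@H](O)c1ccc(OC(=O)OCc2ccccc2)cc1
F7 | step 8 | (3R,4R)-4-[4-(benzyloxycarbonyloxy)phenyl]-3-Fl-oxetan-2-one (cis) | O=C1O[C@@H](c2ccc(OC(=O)OCc3ccccc3)cc2)[C@H]1c1c(OCOC)cc(OCc3ccccc3)c2c(=O)cc(-c3ccc(OCc4ccccc4)cc3)oc12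
F8 | step 3 | 7-O-(methoxymethyl)apigenin | COCOc1cc(O)c2c(=O)cc(-c3ccc(O)cc3)oc2c1
F9 | step 3 | 5,4'-di-O-benzyl-7-O-(methoxymethyl)apigenin | COCOc1cc(OCc2ccccc2)c2c(=O)cc(-c3ccc(OCc4ccccc4)cc3)oc2c1
F10 | step 3 | 5,4'-di-O-benzyl-8-iodo-7-O-(methoxymethyl)apigenin | Ic1c(OCOC)cc(OCc2ccccc2)c2c(=O)cc(-c3ccc(OCc4ccccc4)cc3)oc12
F11 | step 16 | 7''-O-(2,2,2-trichloroethoxysulfonyl) derivative of 24 | O=C1c2c(OCc3ccccc3)cc(OCc3ccccc3)cc2O[C@@H](c2ccc(OC(=O)OCc3ccccc3)cc2)[C@@H]1c1c(OS(=O)(=O)OCC(Cl)(Cl)Cl)cc(OCc3ccccc3)c2c(=O)cc(-c3ccc(OCc4ccccc4)cc3)oc12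
F12 | step 16 | 2,2,2-trichloroethyl ester of 26 at the sulfate | O=C1c2c(O)cc(O)cc2O[C@@H](c2ccc(O)cc2)[C@@H]1c1c(OS(=O)(=O)OCC(Cl)(Cl)Cl)cc(O)c2c(=O)cc(-c3ccc(O)cc3)oc12
A1 | alternative 1 | tert-butyldimethylsilyl ether of 2,3-trans-5,7-bis(benzyloxy)-2-[4-(benzyloxy)phenyl]-3-[4-ethoxy-2-hydroxy-6-(triisopropylsilyloxy)phenyl]chroman-4-ol | CC(C)(C)[Si](C)(C)O[C@H]1c2c(OCc3ccccc3)cc(OCc3ccccc3)cc2O[C@@H](c2ccc(OCc3ccccc3)cc2)[C@@H]1c1c(O[Si](C(C)C)(C(C)C)C(C)C)cc(OCC)cc1O
A2 | alternative 1 | tert-butyldimethylsilyl ether of 2,3-trans-5,7-bis(benzyloxy)-2-[4-(benzyloxy)phenyl]-3-[(triisopropylsilyloxy)ethynyl]chroman-4-ol | CC(C)(C)[Si](C)(C)O[C@H]1c2c(OCc3ccccc3)cc(OCc3ccccc3)cc2O[C@@H](c2ccc(OCc3ccccc3)cc2)[C@@H]1C#CO[Si](C(C)C)(C(C)C)C(C)C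
A3 | alternative 1 | 3-ethoxycyclobut-2-en-1-one | CCOC1=CC(=O)C1
A4 | alternative 2 | (2R,3S)-2-[4-(benzyloxy)phenyl]-3-Fl-5,7-dihydroxychroman-4-one | O=C1c2c(O)cc(O)cc2O[C@@H](c2ccc(OCc3ccccc3)cc2)[C@@H]1c1c(OCOC)cc(OCc3ccccc3)c2c(=O)cc(-c3ccc(OCc4ccccc4)cc3)oc12
A5 | alternative 2 | (2R,3S)-2-[4-(benzyloxy)phenyl]-3-Fl-5-(phenylsulfinyl)-2,3-dihydro-4H-pyran-4-one | O=C1C(S(=O)c2ccccc2)=CO[C@@H](c2ccc(OCc3ccccc3)cc2)[C@@H]1c1c(OCOC)cc(OCc3ccccc3)c2c(=O)cc(-c3ccc(OCc4ccccc4)cc3)oc12
A6 | alternative 2 | 1-methoxy-1,3-bis(trimethylsilyloxy)buta-1,3-diene | COC(O[Si](C)(C)C)=CC(=C)O[Si](C)(C)C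
A7 | alternative 3 | 2,3-trans-5,7-bis(benzyloxy)-2-[4-(benzyloxy)phenyl]-3-{5-(benzyloxy)-2-[4-(benzyloxy)phenyl]-4-oxo-7-(prop-2-enyloxy)-4H-chromen-8-yl}-4-methoxychroman | CO[C@H]1c2c(OCc3ccccc3)cc(OCc3ccccc3)cc2O[C@@H](c2ccc(OCc3ccccc3)cc2)[C@@H]1c1c(OCC=C)cc(OCc3ccccc3)c2c(=O)cc(-c3ccc(OCc4ccccc4)cc3)oc12
A8 | alternative 3 | (E)-5-(benzyloxy)-2-[4-(benzyloxy)phenyl]-8-{2-[4-(benzyloxy)phenyl]ethenyl}-7-(prop-2-enyloxy)-4H-chromen-4-one | C=CCOc1cc(OCc2ccccc2)c2c(=O)cc(-c3ccc(OCc4ccccc4)cc3)oc2c1/C=C/c1ccc(OCc2ccccc2)cc1
A9 | alternative 3 | 3,5-bis(benzyloxy)-2-(dimethoxymethyl)phenol | COC(OC)c1c(O)cc(OCc2ccccc2)cc1OCc1ccccc1
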